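**Strategy**

The pyran ring is cut at C3–C4 and O1–C2. The key step exploits the isoprene unit hidden in that ring: C2 is the β-carbon and C3 the β-methyl carbon of all-E solanesal, C4 the formyl carbon of a salicylaldehyde. One amine-catalysed domino reaction joins the methyl carbon to the aldehyde (vinylogous aldol) and the phenol oxygen to the enal β-carbon (oxa-Michael), which sets the quaternary centre C2 under catalyst control and touches none of the eight chain alkenes. The precursor pair is solanesal and a silyl-protected 2,5-dihydroxy-3,4-dimethylbenzaldehyde; the enal CHO, the activating group, is later excised as CO to leave the 2-methyl group.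

Key step: step 4

Remark on the chemistry: solanesol (all-E nonaprenol) and 2,3-dimethylhydroquinone are taken as commercial. The sense of induction in step 4 is assigned from precedent with diarylprolinol silyl ethers; if the opposite sense were found, the mirror-image catalyst would be used with nothing else changed.

Abbreviation: "C41 chain" = (3E,7E,11E,15E,19E,23E,27E)-4,8,12,16,20,24,28,32-octamethyltritriaconta-3,7,11,15,19,23,27,31-octaen-1-yl, that is CH2CH2 followed by seven E-trisubstituted alkenes and a terminal isopropylidene group.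

**Route**

Step 1
Reactants: 1 solanesol (all-E 3,7,11,15,19,23,27,31,35-nonamethylhexatriaconta-2,6,10,14,18,22,26,30,34-nonaen-1-ol)
Product: 2 all-E solanesal (the corresponding 2-enal)
Conditions: activated MnO2 (excess), hexane, rt, dark
Reagents that add atoms: none
Why: Allylic oxidation with MnO2 is selective for the primary allylic alcohol and leaves the eight isolated trisubstituted alkenes alone, and any 2E/2Z drift is harmless because step 4 passes through a dienamine.

Step 2
Reactants: 3 2,3-dimethylhydroquinone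
Product: 4 2,3-dimethyl-4-(triisopropylsilyloxy)phenol
Conditions: TIPSCl (1 equiv), imidazole, DMF, 0 °C to rt, 3 in threefold excess
Reagents that add atoms: triisopropylsilyl chloride, CC(C)[Si](Cl)(C(C)C)C(C)C
Why: Silyl ether formation on one of the two equivalent phenols of a symmetric diol, with the excess of 3 keeping the bis-ether low; the triisopropylsilyl group should survive amine bases, RhCl(PPh3)3 and the Burgess reagent and leave under fluoride without acid.

Step 3
Reactants: 4 2,3-dimethyl-4-(triisopropylsilyloxy)phenol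
Product: 5 2-hydroxy-3,4-dimethyl-5-(triisopropylsilyloxy)benzaldehyde
Conditions: MgCl2, Et3N, (CH2O)n, MeCN, reflux
Reagents that add atoms: paraformaldehyde (as formaldehyde), C=O
Why: Casnati–Skattebøl ortho-formylation, in which the magnesium phenoxide delivers formaldehyde to the only free position ortho to the free OH and a second formaldehyde oxidises the benzylic alkoxide to the aldehyde.

Step 4
Reactants: 5 2-hydroxy-3,4-dimethyl-5-(triisopropylsilyloxy)benzaldehyde; 2 all-E solanesal
Product: 8 bridged lactol (2R,6R)-9,10-dimethyl-2-(C41 chain)-8-(triisopropylsilyloxy)-3,4,5,6-tetrahydro-2H-2,6-methano-1,5-benzodioxocin-4-ol (either anomer), via dienamine 6 (not isolated), via hydroxy aldehyde 7 (not isolated)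
Conditions: (R)-2-{bis[3,5-bis(trifluoromethyl)phenyl](triethylsilyloxy)methyl}pyrrolidine (30 mol %), PhCO2H (30 mol %), toluene, rt, Ar, dark
Reagents that add atoms: none
Why: The amine and 2 give an iminium ion that loses a proton from the 3-methyl group to form linear dienamine 6, whose terminal CH2 adds to the formyl carbon of 5 (vinylogous aldol, bond C3–C4); the α,β-unsaturated iminium ion that results is attacked at its β-carbon by the ortho phenol oxygen (oxa-Michael, bond O1–C2), hydrolysis frees the catalyst and hydroxy aldehyde 7, and the 4-OH of 7 adds to the CH2CHO arm to give lactol 8. The closest known reaction type is the diarylprolinol silyl ether catalysed domino aldol/oxa-Michael reaction of salicylaldehydes with β-methyl-β-alkyl enals. The pyran ring closes 6-exo-trig (oxygen onto the iminium β-carbon) and the lactol ring 6-exo-trig (4-OH onto the aldehyde). C2 is set in the oxa-Michael step by the catalyst: by analogy with the known reaction, the (R)-amine should give 2R; C4 later ceases to be a stereocentre, and since only the 2,4-cis isomer can lactolise, the reversible aldol step should feed material into 8. The step needs chemoselectivity for one of nine C=C bonds, which the amine secures because only the enal forms an iminium ion, and site selectivity for the methyl over the γ-methylene group, which the less hindered terminal CH2 of dienamine 6 should secure. Direct intermolecular oxa-Michael addition is blocked by the β,β-disubstitution, so the aldol event comes first and the ring closure is intramolecular.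

Step 5
Reactants: 8 bridged lactol
Product: 9 (2R,4R)-2,7,8-trimethyl-2-(C41 chain)-6-(triisopropylsilyloxy)chroman-4-ol
Conditions: RhCl(PPh3)3 (1.2 equiv), degassed toluene, 110 °C, Ar, dark
Reagents that add atoms: none
Why: Tsuji–Wilkinson decarbonylation acting on the open hydroxy aldehyde form 7 of the lactol (formyl C–H oxidative addition, CO extrusion, C–H reductive elimination) should turn the CH2CHO arm into the 2-methyl group without touching C2 or the trisubstituted alkenes, and it is run before any 2H-chromene exists that could ring-open on heating.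

Step 6
Reactants: 9 (2R,4R)-chroman-4-ol
Product: 10 (2R)-2,7,8-trimethyl-2-(C41 chain)-6-(triisopropylsilyloxy)-2H-chromene
Conditions: Burgess reagent (MeO2CNSO2NEt3, inner salt), benzene, 50 °C, dark
Reagents that add atoms: none
Why: Burgess dehydration by syn-elimination of the C4 sulfamate with a C3 hydrogen (the only β-hydrogens) should give the C3=C4 alkene under non-acidic conditions that spare the polyene, at a temperature too low for electrocyclic ring opening of the chromene, which would racemise C2.

Step 7
Reactants: 10 silyl-protected chromene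
Product: 11 plastochromenol-8, (2R)-2,7,8-trimethyl-2-(C41 chain)-2H-chromen-6-ol
Conditions: Bu4NF, AcOH, THF, 0 °C, Ar, dark
Reagents that add atoms: none
Why: Fluoride cleavage of the aryl silyl ether, buffered with acetic acid so that the electron-rich phenoxide is not exposed to air oxidation; C2 and the alkenes are not involved.

**Compound list**

1 | solanesol (all-E nonaprenol) | CC(C)=CCC/C(C)=C/CC/C(C)=C/CC/C(C)=C/CC/C(C)=C/CC/C(C)=C/CC/C(C)=C/CC/C(C)=C/CC/C(C)=C/CO | starting material
2 | all-E solanesal | CC(C)=CCC/C(C)=C/CC/C(C)=C/CC/C(C)=C/CC/C(C)=C/CC/C(C)=C/CC/C(C)=C/CC/C(C)=C/CC/C(C)=C/C=O | intermediate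
3 | 2,3-dimethylhydroquinone | Cc1c(C)c(O)ccc1O | starting material
4 | 2,3-dimethyl-4-(triisopropylsilyloxy)phenol | Cc1c(C)c(O[Si](C(C)C)(C(C)C)C(C)C)ccc1O | intermediate
5 | 2-hydroxy-3,4-dimethyl-5-(triisopropylsilyloxy)benzaldehyde | Cc1c(C)c(O[Si](C(C)C)(C(C)C)C(C)C)cc(C=O)c1O | intermediate
6 | linear dienamine of 2 and the (R)-catalyst, N–CH=CH–C(=CH2)–(C41 chain), E enamine | CC(C)=CCC/C(C)=C/CC/C(C)=C/CC/C(C)=C/CC/C(C)=C/CC/C(C)=C/CC/C(C)=C/CC/C(C)=C/CCC(=C)/C=C/N1CCC[C@@H]1C(O[Si](CC)(CC)CC)(c1cc(C(F)(F)F)cc(C(F)(F)F)c1)c1cc(C(F)(F)F)cc(C(F)(F)F)c1 | intermediate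
7 | 2-[(2R,4R)-4-hydroxy-7,8-dimethyl-2-(C41 chain)-6-(triisopropylsilyloxy)chroman-2-yl]acetaldehyde | CC(C)=CCC/C(C)=C/CC/C(C)=C/CC/C(C)=C/CC/C(C)=C/CC/C(C)=C/CC/C(C)=C/CC/C(C)=C/CC[C@]1(CC=O)C[C@@H](O)c2cc(O[Si](C(C)C)(C(C)C)C(C)C)c(C)c(C)c2O1 | intermediate
8 | (2R,6R)-9,10-dimethyl-2-(C41 chain)-8-(triisopropylsilyloxy)-3,4,5,6-tetrahydro-2H-2,6-methano-1,5-benzodioxocin-4-ol (bridged lactol, anomeric centre open) | CC(C)=CCC/C(C)=C/CC/C(C)=C/CC/C(C)=C/CC/C(C)=C/CC/C(C)=C/CC/C(C)=C/CC/C(C)=C/CC[C@]1(CC(O)O2)C[C@@H]2c3cc(O[Si](C(C)C)(C(C)C)C(C)C)c(C)c(C)c3O1 | intermediate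
9 | (2R,4R)-2,7,8-trimethyl-2-(C41 chain)-6-(triisopropylsilyloxy)chroman-4-ol | CC(C)=CCC/C(C)=C/CC/C(C)=C/CC/C(C)=C/CC/C(C)=C/CC/C(C)=C/CC/C(C)=C/CC/C(C)=C/CC[C@]1(C)C[C@@H](O)c2cc(O[Si](C(C)C)(C(C)C)C(C)C)c(C)c(C)c2O1 | intermediate
10 | (2R)-2,7,8-trimethyl-2-(C41 chain)-6-(triisopropylsilyloxy)-2H-chromene | CC(C)=CCC/C(C)=C/CC/C(C)=C/CC/C(C)=C/CC/C(C)=C/CC/C(C)=C/CC/C(C)=C/CC/C(C)=C/CC[C@]1(C)C=Cc2cc(O[Si](C(C)C)(C(C)C)C(C)C)c(C)c(C)c2O1 | intermediate
11 | plastochromenol-8, (2R)-2,7,8-trimethyl-2-(C41 chain)-2H-chromen-6-ol | CC(C)=CCC/C(C)=C/CC/C(C)=C/CC/C(C)=C/CC/C(C)=C/CC/C(C)=C/CC/C(C)=C/CC/C(C)=C/CC[C@]1(C)C=Cc2cc(O)c(C)c(C)c2O1 | target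

**Count and risks**

Total step count: 7. Longest linear sequence: 6 steps (steps 2, 3, 4, 5, 6, 7, from 3 to 11); the solanesol branch joins after one step.

Steps most likely to fail:

1. Step 4. What may go wrong: slow turnover of the hindered β,β-disubstituted iminium ion, carbon–carbon bond formation through the γ-methylene group instead of the methyl group, or poor facial selectivity in the ring closure. Fallback, setting out from 5 and 1 and returning at 10: Wittig methylenation of 5 (Ph3PCH3Br, KOt-Bu in excess, THF) should give 2,3-dimethyl-4-(triisopropylsilyloxy)-6-vinylphenol F1. Solanesol 1 with methyl chloroformate and pyridine should give solanesyl methyl carbonate F2. A Tsuji–Trost asymmetric allylic etherification of F1 with F2 (Pd2(dba)3·CHCl3, trans-1,2-diaminocyclohexane bis(2-diphenylphosphinobenzamide) ligand, CH2Cl2, rt; ligand antipode chosen for R), which places phenols on the more substituted terminus of prenyl-type allyl complexes, should give the tertiary aryl vinyl ether F3. Ring-closing metathesis between its styrene and vinyl groups (first-generation Grubbs catalyst RuCl2(=CHPh)(PCy3)2, CH2Cl2, rt) would then close C3=C4 and give 10, which goes on to step 7. This makes O1–C2 and C3=C4 in two operations instead of one.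

2. Step 5. What may go wrong: decarbonylation too slow because the hemiacetal rarely opens, so that on long heating thermal loss of water or retro-oxa-Michael opening of the free β-aryloxy aldehyde takes over. Fallback, setting out from 8 and returning at 10: the aldehyde is unmasked first. Pyridinium p-toluenesulfonate (catalytic) with 4 Å molecular sieves in CH2Cl2 at rt should ionise the benzylic lactol C–O bond (assisted by O1) and, after loss of a C3 proton, give (S)-2-[7,8-dimethyl-2-(C41 chain)-6-(triisopropylsilyloxy)-2H-chromen-2-yl]acetaldehyde F4 (same spatial arrangement at C2). The free aldehyde is then decarbonylated under milder conditions (RhCl(PPh3)3, toluene, 60–70 °C, dark) to give 10 directly, so step 6 is not needed. Hydroacylation onto C3=C4 is the side reaction to watch.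

3. Step 6. What may go wrong: ionisation of the ortho-oxygenated benzylic sulfamate, with return of the nitrogen nucleophile or capture of the cation by the first chain alkene, instead of syn-elimination. Fallback, setting out from 9 and returning at 10: oxidation (Dess–Martin periodinane, NaHCO3, CH2Cl2) should give (R)-2,7,8-trimethyl-2-(C41 chain)-6-(triisopropylsilyloxy)chroman-4-one F5. Kinetic enolisation and triflation (KN(SiMe3)2, PhNTf2, THF, −78 °C, short enolate lifetime to avoid retro-oxa-Michael opening) should give (R)-2,7,8-trimethyl-2-(C41 chain)-6-(triisopropylsilyloxy)-2H-chromen-4-yl trifluoromethanesulfonate F6. Reduction with formate (Pd(OAc)2, PPh3, HCO2H, Bu3N, DMF, 40 °C) would then give 10.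

**Further compounds**

F1 | step 4 | 2,3-dimethyl-4-(triisopropylsilyloxy)-6-vinylphenol | C=Cc1cc(O[Si](C(C)C)(C(C)C)C(C)C)c(C)c(C)c1O
F2 | step 4 | all-E solanesyl methyl carbonate | CC(C)=CCC/C(C)=C/CC/C(C)=C/CC/C(C)=C/CC/C(C)=C/CC/C(C)=C/CC/C(C)=C/CC/C(C)=C/CC/C(C)=C/COC(=O)OC
F3 | step 4 | (R)-tertiary aryl ether, ArO–C(CH3)(CH=CH2)(C41 chain) with Ar = 2,3-dimethyl-4-(triisopropylsilyloxy)-6-vinylphenyl | CC(C)=CCC/C(C)=C/CC/C(C)=C/CC/C(C)=C/CC/C(C)=C/CC/C(C)=C/CC/C(C)=C/CC/C(C)=C/CC[C@](C)(C=C)Oc1c(C=C)cc(O[Si](C(C)C)(C(C)C)C(C)C)c(C)c1C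
F4 | step 5 | (S)-2-[7,8-dimethyl-2-(C41 chain)-6-(triisopropylsilyloxy)-2H-chromen-2-yl]acetaldehyde | CC(C)=CCC/C(C)=C/CC/C(C)=C/CC/C(C)=C/CC/C(C)=C/CC/C(C)=C/CC/C(C)=C/CC/C(C)=C/CC[C@]1(CC=O)C=Cc2cc(O[Si](C(C)C)(C(C)C)C(C)C)c(C)c(C)c2O1
F5 | step 6 | (R)-2,7,8-trimethyl-2-(C41 chain)-6-(triisopropylsilyloxy)chroman-4-one | CC(C)=CCC/C(C)=C/CC/C(C)=C/CC/C(C)=C/CC/C(C)=C/CC/C(C)=C/CC/C(C)=C/CC/C(C)=C/CC[C@]1(C)CC(=O)c2cc(O[Si](C(C)C)(C(C)C)C(C)C)c(C)c(C)c2O1
F6 | step 6 | (R)-2,7,8-trimethyl-2-(C41 chain)-6-(triisopropylsilyloxy)-2H-chromen-4-yl trifluoromethanesulfonate | CC(C)=CCC/C(C)=C/CC/C(C)=C/CC/C(C)=C/CC/C(C)=C/CC/C(C)=C/CC/C(C)=C/CC/C(C)=C/CC[C@]1(C)C=C(OS(=O)(=O)C(F)(F)F)c2cc(O[Si](C(C)C)(C(C)C)C(C)C)c(C)c(C)c2O1
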